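**Strategy.** The skeleton is disconnected at one bond only, C1–C2 (cembrane numbering). The 14-membered ring C1–C14, the E-alkenes C7=C8 and C11=C12, the C3/C4 epoxide (a former E-alkene) and the C1 stereocentre with its three-carbon branch C15–C17 are those of (R)-cembrene A. A class 1 terpene cyclase makes this hydrocarbon in one operation from the acyclic, achiral, all-E C20 allylic diphosphate, closing the ring and setting C1. Oxygen is added afterwards: the branch becomes an acrylic acid whose carboxyl group cyclises twice onto the neighbouring alkene (iodolactonisation) to place epoxide and lactone; C14 is hydroxylated last and acetylated.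

Key step: step 3

Assumption: cembrane numbering is used (C1 carries the branch C15–C17, lactone oxygen on C2, epoxide on C3/C4, acetate on C14); C1 of the target has the spatial arrangement of (R)-cembrene A, and the target keeps all twenty carbons of that hydrocarbon (C17 is its =CH2, the carbonyl C16 its methyl), so no carbon is added after the cyclisation.

Step 1
Reactants: 1 (2E,6E,10E)-geranylgeraniol
Product: 3 (2E,6E,10E)-geranylgeranyl chloride, via alkoxysulfonium chloride 2 (not isolated)
Conditions: NCS, Me2S, CH2Cl2, −40 → 0 °C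
Reagents that add atoms: N-chlorosuccinimide, O=C1CCC(=O)N1Cl
Why: Corey–Kim chlorination: chloride displaces the sulfonium-activated oxygen of 2 at the primary allylic carbon (SN2), so neither the position nor the E geometry of the adjacent alkene changes.

Step 2
Reactants: 3 (2E,6E,10E)-geranylgeranyl chloride
Product: 4 (2E,6E,10E)-geranylgeranyl diphosphate (handled as the tris-ammonium salt)
Conditions: (n-Bu4N)3HP2O7, MeCN, rt; then NH4+ ion exchange (Dowex 50W), cellulose chromatography
Reagents that add atoms: tris(tetra-n-butylammonium) hydrogen diphosphate, CCCC[N+](CCCC)(CCCC)CCCC.CCCC[N+](CCCC)(CCCC)CCCC.CCCC[N+](CCCC)(CCCC)CCCC.OP(=O)([O-])OP(=O)([O-])[O-]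
Why: SN2 displacement of the primary allylic chloride by the diphosphate anion in dry acetonitrile is the standard way to allylic diphosphates, and cation exchange gives the ammonium salt that the cyclase accepts.

Step 3
Reactants: 4 (2E,6E,10E)-geranylgeranyl diphosphate
Product: 7 (R)-cembrene A, via geranylgeranyl cation 5 (not isolated), via cembren-15-yl cation 6 (not isolated)
Conditions: recombinant (R)-cembrene A synthase (class 1 diterpene synthase, His-tagged, from E. coli), MgCl2, HEPES pH 7.5, 30 °C, pentane overlay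
Reagents that add atoms: none
Why: Mg2+-assisted ionisation of the diphosphate in the class 1 active site gives the allyl cation 5 (C2–C3–C4), which the folded chain attacks with its distal C1=C15 alkene in the Markovnikov sense, forming C1–C2 and the tertiary cation 6, whose methyl deprotonation leaves the isopropenyl group. The closest known reaction type is exactly this 1,14-macrocyclisation of geranylgeranyl diphosphate by class 1 diterpene synthases, cembrene A synthases among them, run in vitro and in whole cells. The one ring, the 14-membered carbocycle, closes by C–C bond formation between alkene carbon C1 and the allyl terminus C2, with C15 left outside the ring (exo with respect to the reacting alkene). The one new stereocentre, C1, is controlled by the chiral active-site fold, which offers a single face of the C1=C15 alkene to the cation; a synthase characterised for the (R) product is chosen. The step needs 1,14 closure instead of 6- or 10-membered rings, retention of the three E alkenes and loss of a methyl proton instead of water capture; the all-E geometry of 4 and the enzyme template secure these.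

Step 4
Reactants: 7 (R)-cembrene A
Product: 10 (1R,3E,7E,11E)-cembra-3,7,11,15(17)-tetraen-16-ol, via allyllithium 8 (not isolated), via dimethyl allylboronate 9 (not isolated)
Conditions: n-BuLi, TMEDA, hexane, rt; B(OMe)3, THF, −78 °C → rt; H2O2, NaOH, 0 °C
Reagents that add atoms: hydrogen peroxide, OO
Why: Allylic lithiation with n-BuLi·TMEDA removes a proton from the isopropenyl methyl group, the kinetically most acidic allylic position because the 2-substituted allyllithium 8 has two primary termini (as with limonene); borylation and oxidation (C–B to C–O with retention) give the alcohol without touching C1, and both termini of the allyl unit lead to the same product.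

Step 5
Reactants: 10 (1R,3E,7E,11E)-cembra-3,7,11,15(17)-tetraen-16-ol
Product: 11 (1R,3E,7E,11E)-cembra-3,7,11,15(17)-tetraen-16-al
Conditions: MnO2, CH2Cl2, rt
Reagents that add atoms: none
Why: MnO2 oxidises only the allylic primary alcohol, under neutral conditions that neither move the exocyclic double bond nor epimerise C1.

Step 6
Reactants: 11 (1R,3E,7E,11E)-cembra-3,7,11,15(17)-tetraen-16-al
Product: 12 (1R,3E,7E,11E)-cembra-3,7,11,15(17)-tetraen-16-oic acid
Conditions: NaClO2, NaH2PO4, 2-methyl-2-butene, t-BuOH/H2O, 0 °C → rt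
Reagents that add atoms: sodium chlorite, [Na+].[O-]Cl=O
Why: Lindgren–Pinnick oxidation of the enal to the acrylic acid; the large excess of 2-methyl-2-butene removes HOCl before it can attack the ring alkenes.

Step 7
Reactants: 12 (1R,3E,7E,11E)-cembra-3,7,11,15(17)-tetraen-16-oic acid
Product: 13 (1R,3R,4S,7E,11E)-4-iodocembra-7,11,15(17)-trien-16,3-olide
Conditions: I2, NaHCO3, MeCN, 0 °C, dark
Reagents that add atoms: iodine, II
Why: Iodolactonisation: only the δ,ε-alkene C3=C4 lies within reach of the carboxylate (6-exo, δ-lactone), iodine and oxygen add anti, and a chair-like transition state with the ring bonds C1–C14 and C3–C4 both equatorial should put the oxygen on C3 with the 3R configuration.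

Step 8
Reactants: 13 (1R,3R,4S,7E,11E)-4-iodocembra-7,11,15(17)-trien-16,3-olide
Product: 15 (1R,3S,4R,7E,11E)-4-hydroxy-3-(phenylselanyl)cembra-7,11,15(17)-trien-16-oic acid, via epoxy acid 14 (not isolated)
Conditions: LiOH, THF/H2O, 0 °C → rt; then (PhSe)2, NaBH4, EtOH, 70 °C
Reagents that add atoms: lithium hydroxide, [Li+].[OH-]; diphenyl diselenide, c1ccc(cc1)[Se][Se]c1ccccc1
Why: Saponification frees the C3 alkoxide, which displaces the tertiary iodide (inversion at C4) to give the (3R,4R)-epoxide 14, kept as its carboxylate; benzeneselenolate then opens it by SN2 at the less substituted C3 (epoxide to β-hydroxy selenide), so the C4–O bond and its configuration stay.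

Step 9
Reactants: 15 (1R,3S,4R,7E,11E)-4-hydroxy-3-(phenylselanyl)cembra-7,11,15(17)-trien-16-oic acid
Product: 17 (1R,2E,4R,7E,11E)-4-hydroxycembra-2,7,11,15(17)-tetraen-16-oic acid, via selenoxide 16 (not isolated)
Conditions: NaIO4, NaHCO3, MeOH/THF/H2O, 0 °C → rt
Reagents that add atoms: none
Why: Selenoxide syn-elimination can take a hydrogen only from C2 (C4 has none), so the 2E allylic tertiary alcohol forms regiospecifically, and periodate does not epoxidise the ring alkenes.

Step 10
Reactants: 17 (1R,2E,4R,7E,11E)-4-hydroxycembra-2,7,11,15(17)-tetraen-16-oic acid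
Product: 19 (1S,2S,3R,4R,7E,11E)-3,4-epoxycembra-7,11,15(17)-trien-16,2-olide, via iodohydrin lactone 18 (not isolated)
Conditions: I2, NaHCO3, MeCN, 0 °C, dark; then Cs2CO3, MeCN, rt
Reagents that add atoms: none
Why: A second iodolactonisation, now 5-exo onto C2=C3 (oxygen at C2, the carbon remote from the carbinol; anti addition), should give the trans ring fusion because the C1–C14 ring bond sits skew to the alkene; carbonate then closes the epoxide from the tertiary alkoxide with inversion at C3 (halohydrin-to-epoxide closure), which makes the C2/C3 relation threo and, with C4 fixed in step 7, returns the (3R,4R) trans-epoxide.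

Step 11
Reactants: 19 (1S,2S,3R,4R,7E,11E)-3,4-epoxycembra-7,11,15(17)-trien-16,2-olide
Product: 20 (1R,2S,3R,4R,14S,7E,11E)-3,4-epoxy-14-hydroxycembra-7,11,15(17)-trien-16,2-olide
Conditions: P450 BM3 variant (chosen from an active-site mutant panel), NADP+ (cat.), glucose, glucose dehydrogenase, air, KPi pH 8.0, 2% DMSO, 25 °C
Reagents that add atoms: dioxygen, O=O
Why: Proposed new method: no enzyme is yet known that hydroxylates C14 of a cembranolide; the iron-oxo oxidant of the P450 cycle abstracts the pro-S hydrogen of C14 and returns OH to the same face (rebound, retention), so both the site and the 14S configuration depend only on how the variant holds 19; the closest known reaction type is the hydroxylation of ring methylenes in cembranoid diols and in a germacranolide epoxide lactone by engineered P450 BM3 variants, and a variant must be found by screening and, if needed, evolved.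

Step 12
Reactants: 20 (1R,2S,3R,4R,14S,7E,11E)-3,4-epoxy-14-hydroxycembra-7,11,15(17)-trien-16,2-olide
Product: 21 (1R,2S,3R,4R,14S,7E,11E)-14-acetoxy-3,4-epoxycembra-7,11,15(17)-trien-16,2-olide (CNP0294029.1)
Conditions: Ac2O, pyridine, DMAP (cat.), CH2Cl2, 0 °C
Reagents that add atoms: acetic anhydride, CC(=O)OC(C)=O
Why: Standard DMAP-catalysed acylation of the secondary alcohol with retention at C14, run cold on crude 20 so that the free hydroxyl has no time to translactonise.

**Compound list**

1 | (2E,6E,10E)-geranylgeraniol | CC(C)=CCC/C(C)=C/CC/C(C)=C/CC/C(C)=C/CO | starting material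
2 | (2E,6E,10E)-geranylgeranyloxy-dimethylsulfonium chloride | CC(C)=CCC/C(C)=C/CC/C(C)=C/CC/C(C)=C/CO[S+](C)C.[Cl-] | intermediate
3 | (2E,6E,10E)-geranylgeranyl chloride | CC(C)=CCC/C(C)=C/CC/C(C)=C/CC/C(C)=C/CCl | intermediate
4 | (2E,6E,10E)-geranylgeranyl diphosphate (used as tris-ammonium salt) | CC(C)=CCC/C(C)=C/CC/C(C)=C/CC/C(C)=C/COP(=O)(O)OP(=O)(O)O | intermediate
5 | geranylgeranyl allyl cation (enzyme-bound ion pair with diphosphate) | CC(C)=CCC/C(C)=C/CC/C(C)=C/CC/C(C)=C/[CH2+] | intermediate
6 | (1R)-cembra-3,7,11-trien-15-yl cation (enzyme-bound) | C[C+](C)[C@@H]1CC/C(C)=C/CC/C(C)=C/CC/C(C)=C/C1 | intermediate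
7 | (R)-cembrene A | CC(=C)[C@@H]1CC/C(C)=C/CC/C(C)=C/CC/C(C)=C/C1 | intermediate
8 | 2-[(1R)-ring]allyllithium (TMEDA-solvated; lithium on C16) | [Li]CC(=C)[C@@H]1CC/C(C)=C/CC/C(C)=C/CC/C(C)=C/C1 | intermediate
9 | dimethyl 2-[(1R)-ring]allylboronate | COB(OC)CC(=C)[C@@H]1CC/C(C)=C/CC/C(C)=C/CC/C(C)=C/C1 | intermediate
10 | (1R,3E,7E,11E)-cembra-3,7,11,15(17)-tetraen-16-ol | C=C(CO)[C@@H]1CC/C(C)=C/CC/C(C)=C/CC/C(C)=C/C1 | intermediate
11 | (1R,3E,7E,11E)-cembra-3,7,11,15(17)-tetraen-16-al | C=C(C=O)[C@@H]1CC/C(C)=C/CC/C(C)=C/CC/C(C)=C/C1 | intermediate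
12 | (1R,3E,7E,11E)-cembra-3,7,11,15(17)-tetraen-16-oic acid | C=C(C(=O)O)[C@@H]1CC/C(C)=C/CC/C(C)=C/CC/C(C)=C/C1 | intermediate
13 | (1R,3R,4S,7E,11E)-4-iodocembra-7,11,15(17)-trien-16,3-olide (δ-lactone, tertiary iodide) | C=C1C(=O)O[C@@H]2C[C@H]1CC/C(C)=C/CC/C(C)=C/CC[C@]2(C)I | intermediate
14 | (1R,3R,4R,7E,11E)-3,4-epoxycembra-7,11,15(17)-trien-16-oic acid (lithium salt in the flask) | C=C(C(=O)O)[C@@H]1CC/C(C)=C/CC/C(C)=C/CC[C@@]2(C)O[C@@H]2C1 | intermediate
15 | (1R,3S,4R,7E,11E)-4-hydroxy-3-(phenylselanyl)cembra-7,11,15(17)-trien-16-oic acid | C=C(C(=O)O)[C@@H]1CC/C(C)=C/CC/C(C)=C/CC[C@@](C)(O)[C@@H]([Se]c2ccccc2)C1 | intermediate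
16 | selenoxide of 15 (mixture at selenium) | C=C(C(=O)O)[C@@H]1CC/C(C)=C/CC/C(C)=C/CC[C@@](C)(O)[C@@H]([Se](=O)c2ccccc2)C1 | intermediate
17 | (1R,2E,4R,7E,11E)-4-hydroxycembra-2,7,11,15(17)-tetraen-16-oic acid | C=C(C(=O)O)[C@@H]1CC/C(C)=C/CC/C(C)=C/CC[C@@](C)(O)/C=C/1 | intermediate
18 | (1S,2S,3S,4R,7E,11E)-4-hydroxy-3-iodocembra-7,11,15(17)-trien-16,2-olide | C=C1C(=O)O[C@H]2[C@H]1CC/C(C)=C/CC/C(C)=C/CC[C@@](C)(O)[C@H]2I | intermediate
19 | (1S,2S,3R,4R,7E,11E)-3,4-epoxycembra-7,11,15(17)-trien-16,2-olide (trans-fused α-methylene γ-lactone) | C=C1C(=O)O[C@H]2[C@H]1CC/C(C)=C/CC/C(C)=C/CC[C@@]1(C)O[C@H]21 | intermediate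
20 | (1R,2S,3R,4R,14S,7E,11E)-3,4-epoxy-14-hydroxycembra-7,11,15(17)-trien-16,2-olide | C=C1C(=O)O[C@H]2[C@H]1[C@@H](O)C/C(C)=C/CC/C(C)=C/CC[C@@]1(C)O[C@H]21 | intermediate
21 | (1R,2S,3R,4R,14S,7E,11E)-14-acetoxy-3,4-epoxycembra-7,11,15(17)-trien-16,2-olide | C=C1C(=O)O[C@H]2[C@H]1[C@@H](OC(C)=O)C/C(C)=C/CC/C(C)=C/CC[C@@]1(C)O[C@H]21 | target

**Step count.** 12 steps in total; the longest linear sequence is 12 steps (1 → 21).

**Steps most likely to fail**

Step 11 (labelled step). What may go wrong: loss of site selectivity (oxygen insertion at the allylic methylenes C6, C9, C10 or C13, or epoxidation of the ring alkenes), or delivery of oxygen to the wrong face of C14. The fallback uses known chemistry directed by the C2 hydroxyl and sets out from 19. i-Bu2AlH (CH2Cl2, −78 °C) reduces the lactone to the epoxy diol F1, and TBSCl/imidazole silylates the primary allylic hydroxyl to give the silyl ether F2. Et2SiH2 with [Ir(cod)OMe]2 (cat.) turns the free C2 hydroxyl into the diethylhydrosilyl ether F3. [Ir(cod)OMe]2 with 3,4,7,8-tetramethyl-1,10-phenanthroline and norbornene as hydrogen acceptor (THF, 100 °C) then silylates the γ-methylene C14–H to the oxasilolane F4. C15 carries no hydrogen, so C14 is the only γ C(sp3)–H, and C13 is expected trans to the C15 branch on the new ring. Tamao–Fleming oxidation (H2O2, KHCO3, KF) gives the 2,14-diol F5 with the 14R alcohol. A Mitsunobu reaction with acetic acid (PPh3, DIAD) at the less hindered C14 carbinol inverts it to the 14S acetate F6. HF·pyridine frees the primary alcohol to give the diol acetate F7, and MnO2 oxidises the allylic alcohol and closes the lactone onto the C2 hydroxyl. The fallback thereby comes back to the route at the target 21. Its own weak points are the exocyclic alkene under the silylation conditions and the choice between the two secondary hydroxyls in the Mitsunobu step.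

Step 10. What may go wrong: poor facial selectivity in the attack of the carboxylate on C2=C3 (cis ring fusion), or a mismatch with the C4 configuration carried over from step 7; either ends in a diastereomeric epoxide. The fallback sets out from 17 and no longer depends on C4. Re2O7 (cat., CH2Cl2, rt) transposes the tertiary allylic alcohol while the carboxyl group traps C2 under equilibrating conditions. This should give the trans-fused triene lactone F8 with the 3E alkene restored; C4 is sp2 again. i-Bu2AlH gives the allylic diol F9 and TBSCl/imidazole the primary silyl ether F10. VO(acac)2/t-BuOOH epoxidises only the alkene next to the free C2 hydroxyl, threo under allylic 1,3-strain control (the C4 methyl is cis to C2), and gives the epoxy alcohol F2 already met above. TBAF then gives the epoxy diol F1, and MnO2 closes the lactone, so the fallback comes back at 19.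

Step 4. What may go wrong: unselective or incomplete deprotonation, with metalation at ring allylic positions competing. The fallback sets out from 7. 9-BBN (THF) hydroborates only the 1,1-disubstituted alkene, and H2O2/NaOH gives the saturated primary alcohol F11 (both C15 epimers, which does not matter). Dess–Martin periodinane gives the aldehyde F12, and PhSeCl (EtOAc) selenenylates its α-carbon to the seleno aldehyde F13. NaIO4 oxidises this to the selenoxide F14, whose syn-elimination toward the methyl group restores the exocyclic alkene. The fallback comes back at the enal 11.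

**Further compounds**

F1 | step 11 | (1S,2S,3R,4R,7E,11E)-3,4-epoxycembra-7,11,15(17)-triene-2,16-diol | C=C(CO)[C@@H]1CC/C(C)=C/CC/C(C)=C/CC[C@@]2(C)O[C@@H]2[C@H]1O
F2 | step 11 | 16-O-TBS ether of F1 | C=C(CO[Si](C)(C)C(C)(C)C)[C@@H]1CC/C(C)=C/CC/C(C)=C/CC[C@@]2(C)O[C@@H]2[C@H]1O
F3 | step 11 | 2-O-diethylhydrosilyl ether of F2 | C=C(CO[Si](C)(C)C(C)(C)C)[C@@H]1CC/C(C)=C/CC/C(C)=C/CC[C@@]2(C)O[C@@H]2[C@H]1O[SiH](CC)CC
F4 | step 11 | 2-O,14-C-diethylsilylene oxasilolane (C13 trans to the C15 branch on the five-membered ring) | C=C(CO[Si](C)(C)C(C)(C)C)[C@@H]1[C@H]2C/C(C)=C/CC/C(C)=C/CC[C@@]3(C)O[C@@H]3[C@H]1O[Si]2(CC)CC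
F5 | step 11 | 16-O-TBS 3,4-epoxy-2,14-diol with 14R alcohol (C14 epimer of the target series) | C=C(CO[Si](C)(C)C(C)(C)C)[C@@H]1[C@H](O)C/C(C)=C/CC/C(C)=C/CC[C@@]2(C)O[C@@H]2[C@H]1O
F6 | step 11 | 16-O-TBS 14S-acetoxy-3,4-epoxy-2-ol | C=C(CO[Si](C)(C)C(C)(C)C)[C@@H]1[C@@H](OC(C)=O)C/C(C)=C/CC/C(C)=C/CC[C@@]2(C)O[C@@H]2[C@H]1O
F7 | step 11 | 14S-acetoxy-3,4-epoxycembra-7,11,15(17)-triene-2,16-diol | C=C(CO)[C@@H]1[C@@H](OC(C)=O)C/C(C)=C/CC/C(C)=C/CC[C@@]2(C)O[C@@H]2[C@H]1O
F8 | step 10 | (1S,2R,3E,7E,11E)-cembra-3,7,11,15(17)-tetraen-16,2-olide (trans-fused) | C=C1C(=O)O[C@H]2[C@H]1CC/C(C)=C/CC/C(C)=C/CC/C(C)=C/2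
F9 | step 10 | (3E,7E,11E)-cembra-3,7,11,15(17)-tetraene-2,16-diol (C1, C2 as in F8) | C=C(CO)[C@@H]1CC/C(C)=C/CC/C(C)=C/CC/C(C)=C/[C@H]1O
F10 | step 10 | 16-O-TBS ether of F9 | C=C(CO[Si](C)(C)C(C)(C)C)[C@@H]1CC/C(C)=C/CC/C(C)=C/CC/C(C)=C/[C@H]1O
F11 | step 4 | (3E,7E,11E)-cembra-3,7,11-trien-16-ol (C1 as in 7, C15 epimers) | CC(CO)[C@@H]1CC/C(C)=C/CC/C(C)=C/CC/C(C)=C/C1
F12 | step 4 | (3E,7E,11E)-cembra-3,7,11-trien-16-al (C15 epimers) | CC(C=O)[C@@H]1CC/C(C)=C/CC/C(C)=C/CC/C(C)=C/C1
F13 | step 4 | 15-(phenylselanyl)cembra-3,7,11-trien-16-al | CC(C=O)([Se]c2ccccc2)[C@@H]1CC/C(C)=C/CC/C(C)=C/CC/C(C)=C/C1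
F14 | step 4 | selenoxide of F13 | CC(C=O)([Se](=O)c2ccccc2)[C@@H]1CC/C(C)=C/CC/C(C)=C/CC/C(C)=C/C1
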